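Compound numbers are those of the steps and of the list after them.

## Analysis of the target

The target 22 is a flavonol: a 4H-chromen-4-one (rings A and C) with a 3,4,5-trimethoxyphenyl group (ring B) at C2, hydroxyls at C3 and C5, and methoxy groups at C7 and C8. C6 is the only unsubstituted carbon of ring A. There is no stereocenter, so every difficulty is one of regiochemistry and of telling oxygen atoms apart. Two hydroxyls must end up free beside five methyl ethers; both are hydrogen-bonded to the C4 carbonyl, and the 3-hydroxy-4-pyranone unit is sensitive to oxidants and to base in air, so it is best unveiled late. In ring A, C4a is flanked by two oxygen-bearing carbons, C5 and C8a. If these are not distinguished before ring C is closed, closure through the wrong oxygen gives the 5-hydroxy-6,7-dimethoxy isomer, and a route from a permethylated arene must later find the C5 methyl ether among six. The strategy rests on this C5/C8a pair: ring A is built from open-chain pieces so that the C5 oxygen is born as a free phenol from a ketene carbonyl carbon and the C8a oxygen as a silyl ether from an ynol ether, with the C7 and C8 methoxy groups and a masked acetyl group at C4a already in place.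

## Retrosynthetic reasoning

**22 from 21.** The last cut is the O–benzyl bond at C5. A benzyl ether is orthogonal to the five methyl ethers, so its hydrogenolysis frees the C5 hydroxyl without any selective demethylation.

**21 from 19.** Ring C is opened at O1–C2 and the C3 hydroxyl is removed, which leads to the 2'-hydroxychalcone 19. The forward reaction, an Algar–Flynn–Oyamada oxidation, closes the pyranone and installs the C3 oxygen at the right oxidation level in one operation. It needs the C8a oxygen free and the C5 oxygen blocked, which is the situation in 19.

**19 from 17 and 18.** The C2–C3 double bond of the chalcone is cut by a retro-aldol condensation. Ring B and C2 then come from the aldehyde 18, and ring A with C3 and C4 from the acetophenone 17. Both partners are simple, and 18 cannot enolize.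

**17 from 14 via 15.** These steps exchange the roles of the two oxygens. In 14 the C5 oxygen is free and the C8a oxygen is silylated; the cyclization needs the reverse. Benzylation of 14 gives 15, and removal of the silyl group and of the ketal gives 17. No selectivity is asked of any reagent, because the two oxygens already differ in 14.

**14 from 4 and 9.** This is the key disconnection. Ring A is cut at C4a–C5, C5–C6 and C8–C8a, which returns the cyclobutenone 4 (C5, C6, C7, C8 with both methoxy groups) and the siloxyalkyne 9 (C4a with the masked acetyl group, and C8a with its oxygen). The cut is made here because it is the only one that delivers the hydroxyl, the silyl ether, both methyl ethers and the side chain in fixed positions from acyclic or small-ring precursors. The forward reaction has to generate a vinylketene from 4 and add it to 9 with the regiochemistry dictated by the ynol ether.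

**9 from 5 via 6.** The alkyne is traced to an ester by a one-carbon ynolate homologation: the ester carbonyl carbon becomes the oxygen-bearing alkyne carbon, and the ketal-bearing carbon migrates to the new carbon. The ester 6 is the ethylene ketal of 5, so the acetyl group of 17 is carried from the start at the ketone oxidation level.

**4 from 1 via 2 and 3.** The cyclobutenone is a squarate with one carbonyl replaced by CH2. One carbonyl of 1 is reduced to the alcohol 2, the alcohol is acetylated to 3, and the C–O bond is cleaved reductively. Both methoxy groups of 22 at C7 and C8 come from 1 unchanged.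

## Alternatives that were turned down

**Alternative 1:** Ring C is cut at C3–C4 and at C2=C3, so that C3 with its oxygen comes from a one-carbon phosphorus ylide, (benzyloxymethylene)triphenylphosphorane A2, and rings A and B come joined as the O-aroylsalicyloyl chloride A1. In the forward key step A2 is acylated at carbon by A1, a second equivalent of ylide deprotonates the acylphosphonium salt, and the keto ylide olefinates the neighbouring aryl ester carbonyl to close the pyranone as the 3-benzyloxyflavone A3.
- For: it is convergent, makes ring C with the C3 oxygen in one flask, and has no competing five-membered ring closure. On that point it is stronger than the Algar–Flynn–Oyamada step of the chosen route, and it is also shorter.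
- Against: ring A enters as a permethylated salicylic acid made by classical arene substitution, so the C5 oxygen is one methyl ether among six. The last step must cleave exactly that one; chelation to the C4 carbonyl helps, but cleavage in the vicinal methoxy arrays of ring B and of C7/C8 competes. The keto ylide is also stabilized by the α-alkoxy group and must attack an ester carbonyl shielded by two ortho substituents.
- Comparison: the chosen strategy gives up some brevity, and in return the C5 oxygen is never methylated and no selective demethylation is needed.

**Alternative 2:** The cut is at C4–C4a and O1–C2, giving 2,3,5-trimethoxyphenol A4 and (E)-3,4,5-trimethoxycinnamaldehyde A5, which is one homologation away from 18. In the forward key step a boronic acid template joins the two at the only free ortho position of A4, the cyclic boronate fragments to an ortho-quinone methide, and oxa-6π electrocyclization gives the 2H-chromene A6 (racemic; its C2 stereocenter is destroyed later).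
- For: two components and one step assemble the whole skeleton with fixed regiochemistry. In speed of skeletal assembly it is stronger than the chosen route.
- Against: A6 is at the wrong oxidation level at three carbons. C4 must become a carbonyl, C3 must gain a hydroxyl, and C2–C3 must be dehydrogenated, all on a molecule with two very electron-rich arenes and a doubly activated C2–H. Such flavenes tend to ionize to flavylium ions and to disproportionate under oxidants. The C5 oxygen again arrives as a methyl ether that must be singled out at the end.
- Comparison: the chosen route reaches ring C at the final oxidation level in one step from the chalcone and has C5 differentiated from the outset.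

**Alternative 3:** Ring A is cut at C4a–C5 and C8–C8a as a Diels–Alder reaction between the ketene acetal diene A7 and 4-bromobut-3-yn-2-one A8. In the forward key step the nucleophilic diene terminus (C8) bonds to the bromine-bearing β-carbon of the ynone, and the adduct collapses at its mixed silyl methyl ketal carbon and tautomerizes to the bromophenol A9.
- For: the logic is the same as in the chosen route: ring A is made from open-chain parts and the two positions ortho to C4a differ in kind (hydroxyl against bromine). The acetyl group arrives unmasked, and the regiochemistry of such dienes with ynones is predictable. In directness to an acetophenone it is stronger.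
- Against: the bromine at C8a must still be turned into the C8a–O1 bond by a metal-catalysed O-arylation at a carbon flanked by a methoxy group and an acyl group. That is a bond the chosen route obtains in the benzannulation itself. A8 is also an addition–elimination acceptor, so the ketene acetal may displace bromide instead of cycloadding. The diene is hindered at its reacting terminus and must be made as one geometric isomer, and O-arylation of a diketone enol gives a flavone without the C3 hydroxyl, which then needs a separate oxidation.
- Comparison: the chosen route installs both ring A oxygens in the ring-forming step and leaves only standard chalcone chemistry afterwards.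

Key step: step 6

Assumption: 1, 5 and 18 are purchased; the intermediates 2, 3, 11 and 20 are racemic, one enantiomer is drawn, and their stereocenters do not reach the target.

## Route

Step 1
Reactants: 1 dimethyl squarate (3,4-dimethoxycyclobut-3-ene-1,2-dione)
Product: 2 4-hydroxy-2,3-dimethoxycyclobut-2-en-1-one (racemic)
Conditions: LiAlH(Ot-Bu)3, THF, −78 °C; aq. NaH2PO4/Na2HPO4 (pH 7) work-up
Reagents that add atoms: none
Why: The bulky hydride LiAlH(Ot-Bu)3 should add once to one of the two equivalent vinylogous-ester carbonyls (1,2-reduction), and the resulting alkoxide resists further reduction at low temperature; mono-reduction of dialkyl squarates to 4-hydroxycyclobutenones is established, and a neutral work-up avoids acid-induced loss of methanol.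

Step 2
Reactants: 2 4-hydroxy-2,3-dimethoxycyclobut-2-en-1-one
Product: 3 2,3-dimethoxy-4-oxocyclobut-2-en-1-yl acetate (racemic)
Conditions: Ac2O, pyridine, DMAP (cat.), CH2Cl2, 0 °C
Reagents that add atoms: acetic anhydride, CC(=O)OC(C)=O
Why: DMAP-catalysed acylation of a secondary alcohol; the basic medium avoids ionization at C4, and the acetate makes the oxygen a leaving group for the electron-transfer step.

Step 3
Reactants: 3 2,3-dimethoxy-4-oxocyclobut-2-en-1-yl acetate
Product: 4 2,3-dimethoxycyclobut-2-en-1-one
Conditions: SmI2 (2.2 equiv), THF–MeOH, −78 °C
Reagents that add atoms: none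
Why: Reductive cleavage of an α-acyloxy ketone by SmI2 (divalent samarium): two single-electron transfers, loss of acetate, and protonation of the samarium enolate by methanol. The enolate is formed with its double bond between C1 and C4, so kinetic α-protonation at C4 should leave the dimethoxy enone in place, in analogy to the zinc dehalogenation of 4,4-dichlorocyclobutenones.

Step 4
Reactants: 5 ethyl pyruvate
Product: 6 ethyl 2-methyl-1,3-dioxolane-2-carboxylate
Conditions: HOCH2CH2OH, p-TsOH (cat.), toluene, reflux, Dean–Stark
Reagents that add atoms: ethylene glycol, OCCO
Why: Acid-catalysed ketalization of the ketone carbonyl with azeotropic removal of water; the ester is untouched, and the dioxolane protects the future acetyl group from the organolithium reagents of step 5.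

Step 5
Reactants: 6 ethyl 2-methyl-1,3-dioxolane-2-carboxylate
Product: 9 triisopropyl[(2-methyl-1,3-dioxolan-2-yl)ethynyloxy]silane, via dibromo enolate 7 (not isolated), via lithium ynolate 8 (not isolated)
Conditions: CH2Br2, LiTMP (lithium 2,2,6,6-tetramethylpiperidide, from the amine and n-BuLi), THF, −78 °C; then n-BuLi, −78 °C to rt; then i-Pr3SiOTf, −78 to 0 °C
Reagents that add atoms: dibromomethane, BrCBr; triisopropylsilyl trifluoromethanesulfonate, CC(C)[Si](OS(=O)(=O)C(F)(F)F)(C(C)C)C(C)C
Why: Kowalski ynolate formation: LiCHBr2 adds to the ester, the dibromo ketone enolate 7 undergoes bromine–lithium exchange and a carbenoid 1,2-shift of the ketal-bearing carbon to give the ynolate 8, and the hard, bulky silyl triflate should silylate 8 on oxygen. The ketal carbon has no hydrogen, so the ester cannot enolize.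

Step 6
Reactants: 4 2,3-dimethoxycyclobut-2-en-1-one; 9 triisopropyl[(2-methyl-1,3-dioxolan-2-yl)ethynyloxy]silane
Product: 14 4,5-dimethoxy-2-(2-methyl-1,3-dioxolan-2-yl)-3-(triisopropylsilyloxy)phenol, via vinylketene 10 (not isolated), via vinylcyclobutenone 11 (not isolated), via dienylketene 12 (not isolated), via cyclohexadienone 13 (not isolated)
Conditions: toluene (0.5 M), 4 (1.3 equiv), 80 °C then 110 °C, sealed tube
Reagents that add atoms: none
Why: Heating opens 4 by reversible 4π electrocyclic cleavage of its C1–C4 bond to the vinylketene 10, which is trapped by the ynol ether 9 in a [2+2] cycloaddition across the ketene C=C to give the 4-vinylcyclobutenone 11. 11 reopens by a second 4π cleavage in which the methoxy group on the sp3 carbon rotates outward, so that the methoxyvinyl group sits cis to the new ketene in 12. Ring A is then closed by a thermal disrotatory 6π electrocyclization of the dienylketene 12 that forms C5–C6, and the dienone 13 tautomerizes to the phenol 14; the [2+2] step has already formed C4a–C5 and C8–C8a. The closest known reaction is the Danheiser benzannulation of cyclobutenones with trialkylsiloxyalkynes, which gives resorcinol monosilyl ethers; the 2,3-dimethoxy cyclobutenone is a new partner in it, not a new reaction type. No stereocenter is created in 14, and the one in 11 disappears on ring opening. The selectivity needed is the regiochemistry of the [2+2] step: the alkyne carbon remote from oxygen is the nucleophilic one and bonds to the electrophilic ketene carbonyl carbon, as the polarization of the ynol ether demands. This places the ketal-bearing carbon between the ketene-derived hydroxyl (C5) and the silyl ether (C8a) and puts the two methoxy groups at C7 and C8. The two oxygens ortho to C4a are thereby distinguished by their origin and need no selective protection afterwards.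

Step 7
Reactants: 14 4,5-dimethoxy-2-(2-methyl-1,3-dioxolan-2-yl)-3-(triisopropylsilyloxy)phenol
Product: 15 2-[2-(benzyloxy)-4,5-dimethoxy-6-(triisopropylsilyloxy)phenyl]-2-methyl-1,3-dioxolane
Conditions: BnBr, K2CO3, DMF, rt
Reagents that add atoms: benzyl bromide, BrCc1ccccc1
Why: Williamson etherification of the only free phenol (the C5 oxygen); the aryl triisopropylsilyl ether and the ketal should be stable to K2CO3 in DMF at room temperature, and the two oxygens are 1,3 on the ring, so no silyl migration path exists.

Step 8
Reactants: 15 2-[2-(benzyloxy)-4,5-dimethoxy-6-(triisopropylsilyloxy)phenyl]-2-methyl-1,3-dioxolane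
Product: 17 1-[6-(benzyloxy)-2-hydroxy-3,4-dimethoxyphenyl]ethan-1-one, via desilylated phenol 16 (not isolated)
Conditions: n-Bu4NF, THF, 0 °C; then 2 M aq. HCl, rt
Reagents that add atoms: water, O
Why: Fluoride cleaves the aryl silyl ether to the phenol 16, and aqueous acid then hydrolyses the dioxolane to the methyl ketone; benzyl and methyl ethers are inert to both reagents, and the product is stabilized by the hydrogen bond between the new phenol and the carbonyl.

Step 9
Reactants: 17 1-[6-(benzyloxy)-2-hydroxy-3,4-dimethoxyphenyl]ethan-1-one; 18 3,4,5-trimethoxybenzaldehyde
Product: 19 (E)-1-[6-(benzyloxy)-2-hydroxy-3,4-dimethoxyphenyl]-3-(3,4,5-trimethoxyphenyl)prop-2-en-1-one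
Conditions: KOH, EtOH, rt
Reagents that add atoms: none
Why: Claisen–Schmidt condensation: the enolate of the methyl ketone adds to the non-enolizable aldehyde and the aldol loses water to the conjugated enone, whose E geometry is thermodynamically favoured; the chelated 2'-hydroxyl should hold the product as the open chalcone.

Step 10
Reactants: 19 (E)-1-[6-(benzyloxy)-2-hydroxy-3,4-dimethoxyphenyl]-3-(3,4,5-trimethoxyphenyl)prop-2-en-1-one
Product: 21 5-(benzyloxy)-3-hydroxy-7,8-dimethoxy-2-(3,4,5-trimethoxyphenyl)-4H-chromen-4-one, via trans-dihydroflavonol 20 (not isolated)
Conditions: 30% aq. H2O2, NaOH, MeOH, 0 °C to rt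
Reagents that add atoms: hydrogen peroxide, OO
Why: Algar–Flynn–Oyamada oxidation: the phenoxide adds to the enone at C2 (6-endo oxa-Michael), the enolate carbon is hydroxylated by hydrogen peroxide to the trans-dihydroflavonol 20, and 20 is dehydrogenated under the alkaline peroxide conditions to the flavonol. The benzyl ether leaves only the C8a oxygen available for ring closure.

Step 11
Reactants: 21 5-(benzyloxy)-3-hydroxy-7,8-dimethoxy-2-(3,4,5-trimethoxyphenyl)-4H-chromen-4-one
Product: 22 3,5-dihydroxy-7,8-dimethoxy-2-(3,4,5-trimethoxyphenyl)-4H-chromen-4-one
Conditions: H2 (1 atm), Pd/C, EtOAc–MeOH, rt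
Reagents that add atoms: none
Why: Catalytic hydrogenolysis of the aryl benzyl ether; the methyl ethers, the tetrasubstituted C2=C3 enol double bond and the carbonyl should not react at 1 atm and room temperature.

## Compound list

1 | dimethyl squarate (3,4-dimethoxycyclobut-3-ene-1,2-dione) | COC1=C(OC)C(=O)C1=O | starting material
2 | 4-hydroxy-2,3-dimethoxycyclobut-2-en-1-one (racemic, one enantiomer drawn) | COC1=C(OC)C(=O)[C@@H]1O | intermediate
3 | 2,3-dimethoxy-4-oxocyclobut-2-en-1-yl acetate (racemic, one enantiomer drawn) | COC1=C(OC)C(=O)[C@@H]1OC(C)=O | intermediate
4 | 2,3-dimethoxycyclobut-2-en-1-one | COC1=C(OC)C(=O)C1 | intermediate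
5 | ethyl pyruvate | CCOC(=O)C(C)=O | starting material
6 | ethyl 2-methyl-1,3-dioxolane-2-carboxylate | CCOC(=O)C1(C)OCCO1 | intermediate
7 | lithium 2,2-dibromo-1-(2-methyl-1,3-dioxolan-2-yl)ethenolate | [Li+].[O-]C(=C(Br)Br)C1(C)OCCO1 | intermediate (not isolated)
8 | lithium 2-(2-methyl-1,3-dioxolan-2-yl)ethynolate | [Li+].[O-]C#CC1(C)OCCO1 | intermediate (not isolated)
9 | triisopropyl[(2-methyl-1,3-dioxolan-2-yl)ethynyloxy]silane | CC1(C#CO[Si](C(C)C)(C(C)C)C(C)C)OCCO1 | intermediate
10 | 2,3-dimethoxybuta-1,3-dien-1-one | COC(=C)C(OC)=C=O | intermediate (not isolated)
11 | 4-methoxy-4-(1-methoxyethenyl)-2-(2-methyl-1,3-dioxolan-2-yl)-3-(triisopropylsilyloxy)cyclobut-2-en-1-one (racemic, one enantiomer drawn) | COC(=C)[C@]1(OC)C(O[Si](C(C)C)(C(C)C)C(C)C)=C(C2(C)OCCO2)C1=O | intermediate (not isolated)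
12 | (3Z)-4,5-dimethoxy-2-(2-methyl-1,3-dioxolan-2-yl)-3-(triisopropylsilyloxy)hexa-1,3,5-trien-1-one | O=C=C(C1(C)OCCO1)/C(O[Si](C(C)C)(C(C)C)C(C)C)=C(OC)\C(OC)=C | intermediate (not isolated)
13 | 4,5-dimethoxy-2-(2-methyl-1,3-dioxolan-2-yl)-3-(triisopropylsilyloxy)cyclohexa-2,4-dien-1-one | COC1=C(OC)C(O[Si](C(C)C)(C(C)C)C(C)C)=C(C2(C)OCCO2)C(=O)C1 | intermediate (not isolated)
14 | 4,5-dimethoxy-2-(2-methyl-1,3-dioxolan-2-yl)-3-(triisopropylsilyloxy)phenol | CC1(OCCO1)c1c(O)cc(OC)c(OC)c1O[Si](C(C)C)(C(C)C)C(C)C | intermediate
15 | 2-[2-(benzyloxy)-4,5-dimethoxy-6-(triisopropylsilyloxy)phenyl]-2-methyl-1,3-dioxolane | CC1(OCCO1)c1c(OCc2ccccc2)cc(OC)c(OC)c1O[Si](C(C)C)(C(C)C)C(C)C | intermediate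
16 | 3-(benzyloxy)-5,6-dimethoxy-2-(2-methyl-1,3-dioxolan-2-yl)phenol | CC1(OCCO1)c1c(OCc2ccccc2)cc(OC)c(OC)c1O | intermediate (not isolated)
17 | 1-[6-(benzyloxy)-2-hydroxy-3,4-dimethoxyphenyl]ethan-1-one | CC(=O)c1c(OCc2ccccc2)cc(OC)c(OC)c1O | intermediate
18 | 3,4,5-trimethoxybenzaldehyde | COc1cc(C=O)cc(OC)c1OC | starting material
19 | (E)-1-[6-(benzyloxy)-2-hydroxy-3,4-dimethoxyphenyl]-3-(3,4,5-trimethoxyphenyl)prop-2-en-1-one | COc1cc(/C=C/C(=O)c2c(O)c(OC)c(OC)cc2OCc2ccccc2)cc(OC)c1OC | intermediate
20 | trans-5-(benzyloxy)-3-hydroxy-7,8-dimethoxy-2-(3,4,5-trimethoxyphenyl)chroman-4-one (racemic, one enantiomer drawn) | COc1cc([C@@H]2[C@@H](O)C(=O)c3c(OCc4ccccc4)cc(OC)c(OC)c3O2)cc(OC)c1OC | intermediate (not isolated)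
21 | 5-(benzyloxy)-3-hydroxy-7,8-dimethoxy-2-(3,4,5-trimethoxyphenyl)-4H-chromen-4-one | COc1cc(-c2oc3c(OC)c(OC)cc(OCc4ccccc4)c3c(=O)c2O)cc(OC)c1OC | intermediate
22 | 3,5-dihydroxy-7,8-dimethoxy-2-(3,4,5-trimethoxyphenyl)-4H-chromen-4-one (3,5-dihydroxy-7,8,3',4',5'-pentamethoxyflavone) | COc1cc(-c2oc3c(OC)c(OC)cc(O)c3c(=O)c2O)cc(OC)c1OC | target

## Step count and least certain steps

Total: 11 steps. Longest linear sequence: 9 steps (1 to 22 through steps 1–3 and 6–11); the branch from 5 contributes steps 4 and 5.

**Step 6 (key step).** The [2+2] addition may be too slow to compete with dimerization of the vinylketene 10. The nucleophilic alkyne carbon of 9 carries a quaternary ketal carbon, and 10 is an electron-rich ketene. The donor group at C3 of 4 may also raise the temperature needed for ring opening to a point where 9 rearranges to a silylketene or its propargylic ketal ionizes. The product phenol may in addition be acylated by 10.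

The fallback gives up the benzannulation and returns to classical arene chemistry. Setting out from 18, Dakin-type oxidation (H2O2, cat. H2SO4, MeOH) would give 3,4,5-trimethoxyphenol F1. Ortho-acylation (AcOH, BF3·OEt2, heat) would give 1-(6-hydroxy-2,3,4-trimethoxyphenyl)ethan-1-one F2. Chelation-directed cleavage of the methyl ether ortho to the carbonyl (AlCl3, MeCN) would give 1-(2,6-dihydroxy-3,4-dimethoxyphenyl)ethan-1-one F3. Monobenzylation (BnBr, 1 equiv, K2CO3, acetone) at the less hindered hydroxyl, the one next to the ring C–H, would come back to the route at 17. This path has to rely on the steric difference between the two hydroxyls of F3, which the benzannulation makes unnecessary.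

**Step 3.** The delocalized oxocyclobutenyl anion may be protonated at the methoxy-bearing carbon instead of C4, which would transpose the enone and lead to the wrong ring A pattern. Over-reduction of the product ketone and loss of the volatile product on isolation are further risks.

The fallback changes the mechanism from electron transfer to allyl–metal chemistry. Setting out from 3, zerovalent palladium (Pd(PPh3)4, cat.) with n-Bu3SnH in THF would ionize the allylic acetate to an η3-oxocyclobutenyl palladium complex and deliver hydride to the less substituted terminus, C4, coming back to the route at 4. No new compound is made.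

**Step 5.** The carbenoid rearrangement may be slowed by the two oxygen substituents on the migrating carbon, the ynolate 8 may lose alkoxide, and silylation may occur in part at carbon. The product may also decompose on acidic silica through ionization of the propargylic ketal.

The fallback makes the ynolate by oxidation of an acetylide instead of by rearrangement. Setting out from 6, reduction with i-Bu2AlH at −78 °C would give 2-methyl-1,3-dioxolane-2-carbaldehyde F4. Ohira–Bestmann homologation (dimethyl (1-diazo-2-oxopropyl)phosphonate, K2CO3, MeOH) would give 2-ethynyl-2-methyl-1,3-dioxolane F5. Deprotonation with LiN(SiMe3)2, oxidation of the lithium acetylide with LiOOt-Bu to the same ynolate 8, and silylation with i-Pr3SiOTf would come back to the route at 9.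

**Step 10.** The substituent at C6' of the chalcone twists the carbonyl out of the plane of ring A. This can divert the oxidative cyclization toward five-membered ring closure and aurone formation, and oxidative cleavage of the enone by the alkaline peroxide is also possible.

The fallback separates ring closure from C3 oxidation. Setting out from 19, oxidative cyclization with I2 (cat.) in DMSO at 120 °C would give 5-(benzyloxy)-7,8-dimethoxy-2-(3,4,5-trimethoxyphenyl)-4H-chromen-4-one F6. Epoxidation of its C2=C3 bond with dimethyldioxirane in acetone–CH2Cl2 would give the 2,3-epoxyflavanone F7. Acid-catalysed isomerization (p-TsOH, cat., CH2Cl2) would open the epoxide to the 3-hydroxyflavone and come back to the route at 21.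

## Further compounds

F1 | step 6 | 3,4,5-trimethoxyphenol | COc1cc(O)cc(OC)c1OC
F2 | step 6 | 1-(6-hydroxy-2,3,4-trimethoxyphenyl)ethan-1-one | CC(=O)c1c(O)cc(OC)c(OC)c1OC
F3 | step 6 | 1-(2,6-dihydroxy-3,4-dimethoxyphenyl)ethan-1-one | CC(=O)c1c(O)cc(OC)c(OC)c1O
F0 | step 3 | none | none
F4 | step 5 | 2-methyl-1,3-dioxolane-2-carbaldehyde | CC1(C=O)OCCO1
F5 | step 5 | 2-ethynyl-2-methyl-1,3-dioxolane | CC1(C#C)OCCO1
F6 | step 10 | 5-(benzyloxy)-7,8-dimethoxy-2-(3,4,5-trimethoxyphenyl)-4H-chromen-4-one | COc1cc(-c2cc(=O)c3c(OCc4ccccc4)cc(OC)c(OC)c3o2)cc(OC)c1OC
F7 | step 10 | 5-(benzyloxy)-2,3-epoxy-7,8-dimethoxy-2-(3,4,5-trimethoxyphenyl)chroman-4-one (racemic, one enantiomer drawn) | COc1cc([C@@]23O[C@@H]2C(=O)c2c(OCc4ccccc4)cc(OC)c(OC)c2O3)cc(OC)c1OC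
A1 | alternative 1 | 2-(chlorocarbonyl)-3,5,6-trimethoxyphenyl 3,4,5-trimethoxybenzoate | COc1cc(C(=O)Oc2c(OC)c(OC)cc(OC)c2C(Cl)=O)cc(OC)c1OC
A2 | alternative 1 | (benzyloxymethylene)triphenylphosphorane | C(OCc1ccccc1)=P(c1ccccc1)(c1ccccc1)c1ccccc1
A3 | alternative 1 | 3-(benzyloxy)-5,7,8-trimethoxy-2-(3,4,5-trimethoxyphenyl)-4H-chromen-4-one | COc1cc(-c2oc3c(OC)c(OC)cc(OC)c3c(=O)c2OCc2ccccc2)cc(OC)c1OC
A4 | alternative 2 | 2,3,5-trimethoxyphenol | Oc1cc(OC)cc(OC)c1OC
A5 | alternative 2 | (E)-3-(3,4,5-trimethoxyphenyl)prop-2-enal | COc1cc(/C=C/C=O)cc(OC)c1OC
A6 | alternative 2 | 5,7,8-trimethoxy-2-(3,4,5-trimethoxyphenyl)-2H-chromene (racemic, one enantiomer drawn) | COc1cc(OC)c2C=C[C@@H](c3cc(OC)c(OC)c(OC)c3)Oc2c1OC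
A7 | alternative 3 | trimethyl{[(3Z)-1,3,4-trimethoxybuta-1,3-dien-1-yl]oxy}silane | CO/C=C(OC)/C=C(OC)O[Si](C)(C)C
A8 | alternative 3 | 4-bromobut-3-yn-2-one | CC(=O)C#CBr
A9 | alternative 3 | 1-(2-bromo-6-hydroxy-3,4-dimethoxyphenyl)ethanone | CC(=O)c1c(O)cc(OC)c(OC)c1Br
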